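Atom labels: C1 is the CH–OAc carbon, then C2, C3, C4(Me)=C5, C6=C7(iPr), C8, C9, C10 (C(Me)OH) and the oxolane carbons C11–C14 (oxygen between C11 and C14). The oxolane CH2–CH2 bond C12–C13 lies between the carbinol C11 and the C14–C1 pair of C–O carbons, which is the retron of a γ,δ-unsaturated ketone. A Claisen rearrangement therefore forms C12–C13 and closes the 14-membered carbocycle in one operation, by two-carbon ring expansion of a 12-membered 2-methylene oxacycle: a C11–O–C1 lactone, methylenated at C11, with an isopropenyl group (C14, C13) on C1. Ketone reduction and epoxide opening then build the oxolane.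

Key step: step 13

Remark: alcohol 14 is used as the racemate. Compounds 14–20 are therefore 1:1 mixtures of C1 epimers (written without a descriptor at C1); both converge in step 13, where C1 becomes an alkene carbon.

**Fragment C8–C11 and C6–C7 (boronate 9)**

Step 1
Reactants: 1 (R)-citramalic acid
Product: 2 2-[(4R)-2,2,4-trimethyl-5-oxo-1,3-dioxolan-4-yl]acetic acid
Conditions: 2,2-dimethoxypropane, TsOH·H2O (cat.), CH2Cl2, rt
Reagents that add atoms: 2,2-dimethoxypropane COC(C)(C)OC
Why: Acid-catalysed transketalisation closes the five-membered 1,3-dioxolan-4-one on the α-hydroxy acid unit (favoured over the six-membered dioxanone), masking C10–OH and the C11 carboxyl together and leaving the C8 carboxyl free; the chiral-pool stereocentre (C10) is not touched.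

Step 2
Reactants: 2 dioxolanone acid
Product: 3 (5R)-5-(2-hydroxyethyl)-2,2,5-trimethyl-1,3-dioxolan-4-one
Conditions: BH3·THF, THF, 0 °C to rt; MeOH quench
Reagents that add atoms: none
Why: Borane reduces the free carboxylic acid much faster than the lactone-type carbonyl of the dioxolanone, giving the primary alcohol at C8.

Step 3
Reactants: 3 hydroxyethyl dioxolanone
Product: 4 (5R)-5-(2-iodoethyl)-2,2,5-trimethyl-1,3-dioxolan-4-one
Conditions: I2, PPh3, imidazole, CH2Cl2, 0 °C
Reagents that add atoms: iodine II
Why: Appel iodination of the primary alcohol under buffered conditions, run directly on crude 3 so that the alcohol does not translactonise onto the dioxolanone.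

Step 4
Reactants: 5 3-methylbut-1-yne
Product: 7 2-[(1Z)-2-bromo-3-methylbut-1-en-1-yl]-4,4,5,5-tetramethyl-1,3,2-dioxaborolane, via alkenyl dibromoborane 6 (not isolated)
Conditions: BBr3, CH2Cl2, −78 °C; then pinacol, −78 °C to rt
Reagents that add atoms: boron tribromide BrB(Br)Br; pinacol CC(C)(O)C(C)(C)O
Why: syn-Bromoboration of the terminal alkyne places Br on the internal carbon (C7) and boron on C6 on the same side, and pinacol converts the dibromoborane into the pinacol boronate with the Z geometry intact.

Step 5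
Reactants: 4 iodoethyl dioxolanone; 7 (Z)-bromoalkenyl boronate
Product: 9 (5R)-2,2,5-trimethyl-5-[(3E)-4-methyl-3-[(4,4,5,5-tetramethyl-1,3,2-dioxaborolan-2-yl)methylidene]pentyl]-1,3-dioxolan-4-one, via alkylzinc iodide 8 (not isolated)
Conditions: Zn dust, LiCl, THF, 30 °C; then 7, Pd(t-Bu3P)2 (2 mol %), THF, rt
Reagents that add atoms: none
Why: LiCl-mediated zinc insertion gives the ester-tolerant alkylzinc iodide, and Negishi coupling at the C7–Br bond proceeds with retention while the C–B bond stays untouched in the absence of base, so C8 ends cis to boron (the future C5).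

**Fragment C1–C5 with C13, C14 (iodide 14)**

Step 6
Reactants: 10 pent-4-yn-1-ol
Product: 12 (4E)-5-iodo-4-methylpent-4-en-1-ol, via alkenylalane 11 (not isolated)
Conditions: Me3Al (3 equiv), Cp2ZrCl2 (0.25 equiv), CH2Cl2, 0 °C to rt; then I2, THF, −30 °C
Reagents that add atoms: trimethylaluminium C[Al](C)C; iodine II
Why: Zirconium-catalysed syn-carboalumination (Negishi) adds methyl to C4 and aluminium to C5, and iodinolysis with retention gives the E vinyl iodide.

Step 7
Reactants: 12 iodo alcohol
Product: 13 (4E)-5-iodo-4-methylpent-4-enal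
Conditions: Dess–Martin periodinane, NaHCO3, CH2Cl2, 0 °C to rt
Reagents that add atoms: none
Why: Dess–Martin oxidation of the primary alcohol to the aldehyde; the vinyl iodide is inert.

Step 8
Reactants: 13 iodo aldehyde
Product: 14 (3RS,6E)-7-iodo-2,6-dimethylhepta-1,6-dien-3-ol
Conditions: isopropenylmagnesium bromide, THF, −78 °C; aq. NH4Cl
Reagents that add atoms: isopropenylmagnesium bromide C=C(C)[Mg]Br
Why: 1,2-Addition of the alkenyl Grignard reagent to the aldehyde installs C14, its methyl group and C13; the new carbinol centre is not controlled because it becomes sp2 in step 13.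

**Union, ring expansion and endgame**

Step 9
Reactants: 9 alkenyl boronate; 14 iodo dienol
Product: 16 (2R,5E,7E,11RS)-2,11-dihydroxy-2,8,12-trimethyl-5-(propan-2-yl)trideca-5,7,12-trienoic acid, via dienyl dioxolanone 15 (not isolated)
Conditions: PdCl2(dppf) (5 mol %), K3PO4, THF/H2O, 40 °C; then LiOH (aq.), rt; 1 M HCl to pH 3
Reagents that add atoms: lithium hydroxide [Li+].[OH-]
Why: Suzuki–Miyaura coupling joins C5 and C6 with retention at both alkenyl partners, fixing the diene geometry (C3 trans to C6, C8 cis to C5), and hydroxide then saponifies the dioxolanone with loss of acetone.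

Step 10
Reactants: 16 seco acid
Product: 18 (3R,6E,8E,12RS)-3-hydroxy-3,9-dimethyl-6-(propan-2-yl)-12-(prop-1-en-2-yl)oxacyclododeca-6,8-dien-2-one, via mixed anhydride 17 (not isolated)
Conditions: 2,4,6-trichlorobenzoyl chloride, Et3N, THF, rt; then slow addition to DMAP, toluene (0.002 M), 80 °C
Reagents that add atoms: none
Why: Yamaguchi macrolactonisation: the mixed anhydride acylates the secondary allylic C1–OH while the tertiary C10–OH is too hindered to compete, and the rigid diene limits the entropic cost of the 12-membered ring.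

Step 11
Reactants: 18 hydroxy lactone
Product: 19 (3R,6E,8E,12RS)-3,9-dimethyl-6-(propan-2-yl)-12-(prop-1-en-2-yl)-3-[(triethylsilyl)oxy]oxacyclododeca-6,8-dien-2-one
Conditions: TESOTf, 2,6-lutidine, CH2Cl2, −40 to 0 °C
Reagents that add atoms: triethylsilyl triflate CC[Si](CC)(CC)OS(=O)(=O)C(F)(F)F
Why: Silyl triflate with 2,6-lutidine silylates the hindered tertiary alcohol, which must be masked for the titanium methylidene, for the directed epoxidation and for the oxolane closure.

Step 12
Reactants: 19 silyloxy lactone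
Product: 20 12-membered 2-methylidene oxacycle (C11=C12H2 enol ether of 19)
Conditions: Tebbe reagent Cp2Ti(µ-CH2)(µ-Cl)AlMe2, pyridine, THF/toluene, −40 to 0 °C; aq. NaOH; filtration through basic alumina
Reagents that add atoms: Tebbe reagent C[Al](C)C[Ti](Cl)(C1C=CC=C1)C1C=CC=C1
Why: Carbonyl methylenation of the lactone by the titanium methylidene (Tebbe olefination) gives the exocyclic enol ether and brings in C12; the low temperature keeps the product below the threshold of the rearrangement.

Step 13
Reactants: 20 2-methylidene oxacycle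
Product: 21 (2R,5E,7E,11E)-2,8,12-trimethyl-5-(propan-2-yl)-2-[(triethylsilyl)oxy]cyclotetradeca-5,7,11-trien-1-one
Conditions: toluene, Et3N (0.1 equiv), base-washed sealed tube, 130 °C
Reagents that add atoms: none
Why: Thermal [3,3]-sigmatropic (Claisen) rearrangement of the allyl vinyl ether C12=C11–O–C1–C14=C13: the C12–C13 σ-bond forms as the O–C1 bond breaks, giving the C11 ketone and the C14=C1 alkene. The closest known reaction type is the Claisen ring expansion of 2-methylene oxacycles that carry an alkenyl group next to oxygen, made by Tebbe methylenation of lactones. The 14-membered carbocycle is closed by a concerted suprafacial six-centre process in which the 12-membered oxacycle (O, C11, C10 to C2, C1) holds C12 and C13 over each other while the old ring opens in the same event, so the closure is unimolecular and needs no high dilution. No stereocentre is created (C12 and C13 are CH2; C1 becomes sp2, so both C1 epimers of 20 converge) and C10 is not involved. The selectivity needed is the E geometry at C14=C1, which a chair transition state with the C1–C2 ring bond pseudo-equatorial should secure, the nine-atom tether C2–C10 being long enough to span it. Base-washed glass and Et3N keep the exocyclic enol ether from isomerising or hydrolysing, and 130 °C stays below the onset of 1,5-hydrogen shifts in the diene.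

Step 14
Reactants: 21 macrocyclic ketone
Product: 22 (1S,2R,5E,7E,11E)-2,8,12-trimethyl-5-(propan-2-yl)-2-[(triethylsilyl)oxy]cyclotetradeca-5,7,11-trien-1-ol
Conditions: (R)-2-methyl-CBS-oxazaborolidine (30 mol %), catecholborane, toluene, −78 to −40 °C
Reagents that add atoms: none
Why: Corey–Bakshi–Shibata reduction: the ketone binds with the quaternary C10 as the large and C12H2 as the small substituent, so the (R)-catalyst should deliver hydride to the face that gives the (11S)-alcohol, overriding any bias from C10.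

Step 15
Reactants: 22 macrocyclic alcohol
Product: 24 oxolane alcohol (target skeleton with free C1–OH and C10–OSiEt3; 1S,10R,11S,14R), via epoxy alcohol 23 (not isolated)
Conditions: Hf(OtBu)4 (10 mol %), C2-symmetric bis-hydroxamic acid ligand from trans-cyclohexane-1,2-diamine (11 mol %; antipode chosen for the (14S,1S) face), cumene hydroperoxide, 4 Å MS, toluene, 0 °C to rt; then CSA (5 mol %), CH2Cl2, 0 °C
Reagents that add atoms: cumene hydroperoxide CC(C)(OO)c1ccccc1
Why: Hydroxyl-directed asymmetric epoxidation: the C11 hafnium alkoxide delivers the peroxide oxygen only to the bishomoallylic C14=C1 alkene (the diene is out of reach and C10–O is silylated), with the chiral ligand fixing the face to give the (14S,1S)-epoxide, and acid then triggers 5-exo opening by C11–OH at the tertiary C14 with inversion (14R), which sets the cis-2,5 oxolane and leaves C1–OH with its S configuration.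

Step 16
Reactants: 24 oxolane alcohol
Product: 25 10-O-triethylsilyl ether of the target
Conditions: Ac2O, DMAP, pyridine, CH2Cl2, rt
Reagents that add atoms: acetic anhydride CC(=O)OC(C)=O
Why: DMAP-catalysed acetylation of the only free hydroxyl group (secondary C1–OH).

Step 17
Reactants: 25 silyl-protected acetate
Product: 26 target CNP0199953.1
Conditions: HF·pyridine, pyridine/THF, 0 °C to rt
Reagents that add atoms: none
Why: Fluoride cleaves the tertiary triethylsilyl ether under buffered conditions that leave the acetate, the diene and the oxolane untouched.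

**Compound list**

1 | (R)-citramalic acid, (2R)-2-hydroxy-2-methylbutanedioic acid | OC(=O)C[C@@](C)(O)C(=O)O | starting material
2 | 2-[(4R)-2,2,4-trimethyl-5-oxo-1,3-dioxolan-4-yl]acetic acid | OC(=O)C[C@@]1(C)OC(C)(C)OC1=O | intermediate
3 | (5R)-5-(2-hydroxyethyl)-2,2,5-trimethyl-1,3-dioxolan-4-one | OCC[C@@]1(C)OC(C)(C)OC1=O | intermediate
4 | (5R)-5-(2-iodoethyl)-2,2,5-trimethyl-1,3-dioxolan-4-one | ICC[C@@]1(C)OC(C)(C)OC1=O | intermediate
5 | 3-methylbut-1-yne | CC(C)C#C | starting material
6 | dibromo[(1Z)-2-bromo-3-methylbut-1-en-1-yl]borane (not isolated) | CC(C)/C(Br)=C/B(Br)Br | intermediate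
7 | 2-[(1Z)-2-bromo-3-methylbut-1-en-1-yl]-4,4,5,5-tetramethyl-1,3,2-dioxaborolane (Br cis to B) | CC(C)/C(Br)=C/B1OC(C)(C)C(C)(C)O1 | intermediate
8 | {2-[(4R)-2,2,4-trimethyl-5-oxo-1,3-dioxolan-4-yl]ethyl}zinc iodide (not isolated) | I[Zn]CC[C@@]1(C)OC(C)(C)OC1=O | intermediate
9 | (5R)-2,2,5-trimethyl-5-[(3E)-4-methyl-3-[(4,4,5,5-tetramethyl-1,3,2-dioxaborolan-2-yl)methylidene]pentyl]-1,3-dioxolan-4-one (C8 chain cis to B) | CC(C)/C(CC[C@@]1(C)OC(C)(C)OC1=O)=C/B2OC(C)(C)C(C)(C)O2 | intermediate
10 | pent-4-yn-1-ol | C#CCCCO | starting material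
11 | [(1E)-5-[(dimethylalumanyl)oxy]-2-methylpent-1-en-1-yl]dimethylalumane (not isolated) | C[Al](C)/C=C(\C)CCCO[Al](C)C | intermediate
12 | (4E)-5-iodo-4-methylpent-4-en-1-ol | OCCC/C(C)=C/I | intermediate
13 | (4E)-5-iodo-4-methylpent-4-enal | O=CCC/C(C)=C/I | intermediate
14 | (3RS,6E)-7-iodo-2,6-dimethylhepta-1,6-dien-3-ol | C=C(C)C(O)CC/C(C)=C/I | intermediate
15 | (5R)-5-[(3E,5E,9RS)-9-hydroxy-6,10-dimethyl-3-(propan-2-yl)undeca-3,5,10-trien-1-yl]-2,2,5-trimethyl-1,3-dioxolan-4-one (not isolated) | C=C(C)C(O)CC/C(C)=C/C=C(/C(C)C)CC[C@@]1(C)OC(C)(C)OC1=O | intermediate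
16 | (2R,5E,7E,11RS)-2,11-dihydroxy-2,8,12-trimethyl-5-(propan-2-yl)trideca-5,7,12-trienoic acid | C=C(C)C(O)CC/C(C)=C/C=C(/C(C)C)CC[C@@](C)(O)C(=O)O | intermediate
17 | mixed anhydride of 16 with 2,4,6-trichlorobenzoic acid (not isolated) | C=C(C)C(O)CC/C(C)=C/C=C(/C(C)C)CC[C@@](C)(O)C(=O)OC(=O)c1c(Cl)cc(Cl)cc1Cl | intermediate
18 | (3R,6E,8E,12RS)-3-hydroxy-3,9-dimethyl-6-(propan-2-yl)-12-(prop-1-en-2-yl)oxacyclododeca-6,8-dien-2-one | C=C(C)C1CC/C(C)=C/C=C(/C(C)C)CC[C@@](C)(O)C(=O)O1 | intermediate
19 | (3R,6E,8E,12RS)-3,9-dimethyl-6-(propan-2-yl)-12-(prop-1-en-2-yl)-3-[(triethylsilyl)oxy]oxacyclododeca-6,8-dien-2-one | C=C(C)C1CC/C(C)=C/C=C(/C(C)C)CC[C@@](C)(O[Si](CC)(CC)CC)C(=O)O1 | intermediate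
20 | triethyl{[(3R,6E,8E,12RS)-3,9-dimethyl-2-methylidene-6-(propan-2-yl)-12-(prop-1-en-2-yl)oxacyclododeca-6,8-dien-3-yl]oxy}silane | C=C(C)C1CC/C(C)=C/C=C(/C(C)C)CC[C@@](C)(O[Si](CC)(CC)CC)C(=C)O1 | intermediate
21 | (2R,5E,7E,11E)-2,8,12-trimethyl-5-(propan-2-yl)-2-[(triethylsilyl)oxy]cyclotetradeca-5,7,11-trien-1-one | O=C1CC/C(C)=C/CC/C(C)=C/C=C(/C(C)C)CC[C@@]1(C)O[Si](CC)(CC)CC | intermediate
22 | (1S,2R,5E,7E,11E)-2,8,12-trimethyl-5-(propan-2-yl)-2-[(triethylsilyl)oxy]cyclotetradeca-5,7,11-trien-1-ol | O[C@H]1CC/C(C)=C/CC/C(C)=C/C=C(/C(C)C)CC[C@@]1(C)O[Si](CC)(CC)CC | intermediate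
23 | (11S)-alcohol 22 with a (14S,1S)-oxirane in place of the C14=C1 alkene (not isolated) | O[C@H]1CC[C@]2(C)O[C@H]2CC/C(C)=C/C=C(/C(C)C)CC[C@@]1(C)O[Si](CC)(CC)CC | intermediate
24 | (1S,10R,11S,14R)-oxolane alcohol: target skeleton with C1–OH free and C10–OSiEt3 | O[C@H]1CC/C(C)=C/C=C(/C(C)C)CC[C@@](C)(O[Si](CC)(CC)CC)[C@@H]2CC[C@@]1(C)O2 | intermediate
25 | 10-O-triethylsilyl ether of the target (C1–OAc, C10–OSiEt3) | CC(=O)O[C@H]1CC/C(C)=C/C=C(/C(C)C)CC[C@@](C)(O[Si](CC)(CC)CC)[C@@H]2CC[C@@]1(C)O2 | intermediate
26 | CNP0199953.1, (1S,10R,11S,14R)-1-acetoxy-11,14-epoxy macrocycle with C10–OH (cembrane numbering: 7S,8R,11S,12R-8,11-epoxycembra-1,3-diene-7,12-diol 7-acetate) | CC(=O)O[C@H]1CC/C(C)=C/C=C(/C(C)C)CC[C@@](C)(O)[C@@H]2CC[C@@]1(C)O2 | target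

Total step count: 17
Longest linear sequence: 13 steps (steps 1, 2, 3, 5, 9, 10, 11, 12, 13, 14, 15, 16, 17)

**Steps most likely to fail**

Step 13 (ring-expanding Claisen rearrangement). The exocyclic enol ether may isomerise into the ring or hydrolyse before it rearranges, and the rearrangement may leak through a boat or axial-chair pathway, eroding the E geometry at C14=C1. The fallback is a stepwise polar equivalent that forms the same bond in the same ring closure. It sets out from 20: mild acid hydrolysis (PPTS, wet THF, rt) opens the enol ether to the hydroxy methyl ketone (3R,6E,8E,12RS)-12-hydroxy-3,9,13-trimethyl-6-(propan-2-yl)-3-[(triethylsilyl)oxy]tetradeca-6,8,13-trien-2-one F1. Thionyl chloride in Et2O at 0 °C converts its 2-methylallylic alcohol, with allylic transposition, into the primary E allylic chloride (3R,6E,8E,12E)-14-chloro-3,9,13-trimethyl-6-(propan-2-yl)-3-[(triethylsilyl)oxy]tetradeca-6,8,12-trien-2-one F2. Slow addition of F2 to LiHMDS in THF (0.002 M, −78 to 0 °C, NaI cat.) generates the only possible enolate (at C12, since C10 is quaternary) and alkylates it at C13, closing the 14-membered ring and coming back to the route at 21.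

Step 15 (directed epoxidation and oxolane closure). The catalyst and the (11S)-alkoxide may be a mismatched pair, giving poor facial selectivity and slow turnover at the hindered alkoxide, with background oxidation of the diene. The fallback moves the control from the substrate-bound metal alkoxide to a chiral dioxirane. It sets out from 22: Shi epoxidation with the L-fructose-derived ketone (Oxone 2KHSO5·KHSO4·K2SO4 as limiting reagent, K2CO3 buffer, MeCN/dimethoxymethane/H2O, −10 °C, stopped at partial conversion to spare the diene) should give the same (14S,1S)-epoxy alcohol 23, which CSA closes to the oxolane; the route is rejoined at 24. This fallback makes no compound outside the list (F0).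

Step 10 (macrolactonisation). Acyl transfer to the hindered α-quaternary carbonyl may be slow, so that oligomerisation competes with closure of the 12-membered ring. The fallback makes the ester bond between two molecules and closes the ring at the diene instead. It sets out from 9 and 14: LiOH (THF/H2O) saponifies 9 to (2R,5E)-2-hydroxy-2-methyl-5-(propan-2-yl)-6-(4,4,5,5-tetramethyl-1,3,2-dioxaborolan-2-yl)hex-5-enoic acid F3. Esterification of F3 with 14 (EDC·HCl, DMAP, CH2Cl2) gives the iodo boronate ester F4. Intramolecular Suzuki–Miyaura coupling of F4 (PdCl2(dppf), K3PO4, THF/H2O, 0.002 M, 45 °C) forms the C5–C6 bond and the 12-membered ring, coming back to the route at 18.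

Further compounds
F1 | step 13 | (3R,6E,8E,12RS)-12-hydroxy-3,9,13-trimethyl-6-(propan-2-yl)-3-[(triethylsilyl)oxy]tetradeca-6,8,13-trien-2-one | C=C(C)C(O)CC/C(C)=C/C=C(/C(C)C)CC[C@@](C)(O[Si](CC)(CC)CC)C(C)=O
F2 | step 13 | (3R,6E,8E,12E)-14-chloro-3,9,13-trimethyl-6-(propan-2-yl)-3-[(triethylsilyl)oxy]tetradeca-6,8,12-trien-2-one | ClC/C(C)=C/CC/C(C)=C/C=C(/C(C)C)CC[C@@](C)(O[Si](CC)(CC)CC)C(C)=O
F0 | step 15 | none | none
F3 | step 10 | (2R,5E)-2-hydroxy-2-methyl-5-(propan-2-yl)-6-(4,4,5,5-tetramethyl-1,3,2-dioxaborolan-2-yl)hex-5-enoic acid | CC(C)/C(CC[C@@](C)(O)C(=O)O)=C/B1OC(C)(C)C(C)(C)O1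
F4 | step 10 | (3RS,6E)-7-iodo-2,6-dimethylhepta-1,6-dien-3-yl ester of F3 | CC(C)/C(CC[C@@](C)(O)C(=O)OC(CC/C(C)=C/I)C(C)=C)=C/B1OC(C)(C)C(C)(C)O1
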